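**Assumptions:** the stereocentre in the SMILES is read as (S). (+)-Sparteine, 3,5-dimethoxy-4-methylbenzaldehyde, 4-methylpent-3-en-1-ol and angelic acid are bought.

## Retrosynthetic overview

1. Target 15 comes from the trimethyl ether 13 by oxidative demethylation to a para-quinone and reduction in the same pot; 13 comes from alcohol 10 and angelic acid 11.
2. Alcohol 10 comes from the α-carbamoyloxy aryl ketone 8 by methylenation and reductive removal of the carbamate.
3. Key disconnection, C2–C3: a chiral α-oxy carbanion 6 (lithiated homoprenyl carbamate, the carbonyl carbon of 4-methylpent-3-enal with reversed polarity) adds to the aldehyde carbon of 3. Two carbons that are normally both electrophilic are joined, and (+)-sparteine sets the stereocentre in the same step.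
4. Aldehyde 3 comes from 1 by bromination and copper-catalysed methoxylation; carbamate 5 comes from alcohol 4.
5. No ring is formed: the benzene ring is bought with 1 and only changes oxidation level (arene, quinone, hydroquinone) in the last step.

## Route

**Step 1**
Reactants: 1 3,5-dimethoxy-4-methylbenzaldehyde
Product: 2 2-bromo-3,5-dimethoxy-4-methylbenzaldehyde
Conditions: NBS (1.05 equiv), MeCN, rt, dark
Reagents that add atoms: N-bromosuccinimide, O=C1CCC(=O)N1Br
Why: Electrophilic aromatic bromination; the only free ring positions (C2 and C6, equivalent) are ortho/para to the two methoxy groups, so one regioisomer forms, and a polar solvent without initiator avoids benzylic bromination.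

**Step 2**
Reactants: 2 2-bromo-3,5-dimethoxy-4-methylbenzaldehyde
Product: 3 2,3,5-trimethoxy-4-methylbenzaldehyde
Conditions: NaOMe (5 equiv), CuBr (10 mol %), EtOAc (20 mol %), MeOH/DMF, 100 °C
Reagents that add atoms: sodium methoxide, [Na+].[O-]C
Why: Ullmann-type methoxylation catalysed by monovalent copper and accelerated by the ortho-formyl group (the classical bromovanillin-to-syringaldehyde reaction type); the aldehyde has no α-hydrogen.

**Step 3**
Reactants: 4 4-methylpent-3-en-1-ol
Product: 5 4-methylpent-3-en-1-yl N,N-diisopropylcarbamate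
Conditions: NaH, THF, 0 °C; then (i-Pr)2NCOCl, reflux
Reagents that add atoms: N,N-diisopropylcarbamoyl chloride, CC(C)N(C(C)C)C(=O)Cl
Why: O-Carbamoylation of the sodium alkoxide (nucleophilic acyl substitution) installs the directing and dipole-stabilising group needed for α-deprotonation.

**Step 4**
Reactants: 5 4-methylpent-3-en-1-yl N,N-diisopropylcarbamate, 3 2,3,5-trimethoxy-4-methylbenzaldehyde
Product: 7 (1RS,2S)-1-hydroxy-5-methyl-1-(2,3,5-trimethoxy-4-methylphenyl)hex-4-en-2-yl N,N-diisopropylcarbamate, via lithiated carbamate 6 (not isolated)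
Conditions: 5 (1.3 equiv), s-BuLi (1.25 equiv), (+)-sparteine (1.3 equiv), Et2O, −78 °C, 5 h; then 3 (1.0 equiv), −78 °C, 2 h; AcOH/Et2O quench at −78 °C
Reagents that add atoms: none
Why: Hoppe asymmetric deprotonation: s-BuLi/(+)-sparteine removes the pro-R α-proton to give the configurationally stable, carbamate-chelated (R)-α-lithio species 6, which adds to the aldehyde with retention and fixes C2 as (S) (mirror image of the (−)-sparteine series); the carbinol epimers converge in step 5 and the cold acid quench prevents carbamoyl migration.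

**Step 5**
Reactants: 7 (1RS,2S)-1-hydroxy-5-methyl-1-(2,3,5-trimethoxy-4-methylphenyl)hex-4-en-2-yl N,N-diisopropylcarbamate
Product: 8 (2S)-5-methyl-1-oxo-1-(2,3,5-trimethoxy-4-methylphenyl)hex-4-en-2-yl N,N-diisopropylcarbamate
Conditions: Dess–Martin periodinane (1.3 equiv), CH2Cl2, 0 °C to rt
Reagents that add atoms: none
Why: Dess–Martin oxidation of the benzylic alcohol converges both epimers to one ketone under neutral, non-enolising conditions, so the α-carbamoyloxy stereocentre is kept.

**Step 6**
Reactants: 8 (2S)-5-methyl-1-oxo-1-(2,3,5-trimethoxy-4-methylphenyl)hex-4-en-2-yl N,N-diisopropylcarbamate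
Product: 9 (3S)-6-methyl-2-(2,3,5-trimethoxy-4-methylphenyl)hepta-1,5-dien-3-yl N,N-diisopropylcarbamate
Conditions: Zn, CH2Br2, TiCl4, THF (reagent pre-formed at 0–5 °C); then 8 in CH2Cl2, 0 °C to rt
Reagents that add atoms: dibromomethane, BrCBr
Why: Takai–Lombardo methylenation (gem-dizinc/titanium methylene transfer) is non-basic and ketone-selective, so the epimerisable α-stereocentre and the carbamate carbonyl are left alone.

**Step 7**
Reactants: 9 (3S)-6-methyl-2-(2,3,5-trimethoxy-4-methylphenyl)hepta-1,5-dien-3-yl N,N-diisopropylcarbamate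
Product: 10 (3S)-6-methyl-2-(2,3,5-trimethoxy-4-methylphenyl)hepta-1,5-dien-3-ol
Conditions: LiAlH4 (4 equiv), THF, reflux; then H2O work-up
Reagents that add atoms: none
Why: Reductive decarbamoylation: hydride attacks the carbamate carbonyl and releases the alkoxide without breaking the C3–O bond, so the configuration is retained; aryl ethers and the unactivated alkenes are inert.

**Step 8**
Reactants: 10 (3S)-6-methyl-2-(2,3,5-trimethoxy-4-methylphenyl)hepta-1,5-dien-3-ol, 11 angelic acid ((2Z)-2-methylbut-2-enoic acid)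
Product: 13 (3S)-6-methyl-2-(2,3,5-trimethoxy-4-methylphenyl)hepta-1,5-dien-3-yl (2Z)-2-methylbut-2-enoate, via mixed angelic anhydride 12 (not isolated)
Conditions: 11, 2,4,6-trichlorobenzoyl chloride, Et3N, toluene, rt, 2 h; then 10, 80 °C, 24–48 h (no DMAP)
Reagents that add atoms: none
Why: Yamaguchi-type mixed-anhydride esterification run without a nucleophilic catalyst acylates on oxygen (retention at C3) and is the established way to make angelates without Z-to-E isomerisation to the tiglate.

**Step 9**
Reactants: 13 (3S)-6-methyl-2-(2,3,5-trimethoxy-4-methylphenyl)hepta-1,5-dien-3-yl (2Z)-2-methylbut-2-enoate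
Product: 15 (3S)-2-(2,5-dihydroxy-3-methoxy-4-methylphenyl)-6-methylhepta-1,5-dien-3-yl (2Z)-2-methylbut-2-enoate, via quinone 14 (not isolated)
Conditions: (NH4)2Ce(NO3)6 (2.5 equiv), MeCN/H2O 2:1, 0 °C, 15 min; then EtOAc, sat. aq Na2S2O4, rt, argon, until colourless
Reagents that add atoms: water, SMILES O
Why: Oxidative demethylation of the para-dimethoxy pair by tetravalent cerium gives the 2-methoxy-para-quinone (both carbonyl oxygens come from water, the methyl groups leave as methanol), and dithionite reduces it at once to the hydroquinone before the vinylquinone can dimerise; the ester, the alkenes and C3 are not touched.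

## Compound list

1 | 3,5-dimethoxy-4-methylbenzaldehyde | O=Cc1cc(OC)c(C)c(OC)c1 | starting material
2 | 2-bromo-3,5-dimethoxy-4-methylbenzaldehyde | O=Cc1cc(OC)c(C)c(OC)c1Br | intermediate
3 | 2,3,5-trimethoxy-4-methylbenzaldehyde | O=Cc1cc(OC)c(C)c(OC)c1OC | intermediate
4 | 4-methylpent-3-en-1-ol | CC(C)=CCCO | starting material
5 | 4-methylpent-3-en-1-yl N,N-diisopropylcarbamate | CC(C)=CCCOC(=O)N(C(C)C)C(C)C | intermediate
6 | (1R)-1-lithio-4-methylpent-3-en-1-yl N,N-diisopropylcarbamate, (+)-sparteine complex (ligand not drawn) | [Li][C@H](CC=C(C)C)OC(=O)N(C(C)C)C(C)C | intermediate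
7 | (1RS,2S)-1-hydroxy-5-methyl-1-(2,3,5-trimethoxy-4-methylphenyl)hex-4-en-2-yl N,N-diisopropylcarbamate (both C1 epimers) | OC(c1cc(OC)c(C)c(OC)c1OC)[C@H](CC=C(C)C)OC(=O)N(C(C)C)C(C)C | intermediate
8 | (2S)-5-methyl-1-oxo-1-(2,3,5-trimethoxy-4-methylphenyl)hex-4-en-2-yl N,N-diisopropylcarbamate | O=C(c1cc(OC)c(C)c(OC)c1OC)[C@H](CC=C(C)C)OC(=O)N(C(C)C)C(C)C | intermediate
9 | (3S)-6-methyl-2-(2,3,5-trimethoxy-4-methylphenyl)hepta-1,5-dien-3-yl N,N-diisopropylcarbamate | C=C(c1cc(OC)c(C)c(OC)c1OC)[C@H](CC=C(C)C)OC(=O)N(C(C)C)C(C)C | intermediate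
10 | (3S)-6-methyl-2-(2,3,5-trimethoxy-4-methylphenyl)hepta-1,5-dien-3-ol | C=C(c1cc(OC)c(C)c(OC)c1OC)[C@H](CC=C(C)C)O | intermediate
11 | angelic acid, (2Z)-2-methylbut-2-enoic acid | C/C=C(/C)C(=O)O | starting material
12 | (2Z)-2-methylbut-2-enoic 2,4,6-trichlorobenzoic anhydride | C/C=C(/C)C(=O)OC(=O)c1c(Cl)cc(Cl)cc1Cl | intermediate
13 | (3S)-6-methyl-2-(2,3,5-trimethoxy-4-methylphenyl)hepta-1,5-dien-3-yl (2Z)-2-methylbut-2-enoate | C=C(c1cc(OC)c(C)c(OC)c1OC)[C@H](CC=C(C)C)OC(=O)/C(C)=C\C | intermediate
14 | (3S)-2-(5-methoxy-4-methyl-3,6-dioxocyclohexa-1,4-dien-1-yl)-6-methylhepta-1,5-dien-3-yl (2Z)-2-methylbut-2-enoate | C=C(C1=CC(=O)C(C)=C(OC)C1=O)[C@H](CC=C(C)C)OC(=O)/C(C)=C\C | intermediate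
15 | (3S)-2-(2,5-dihydroxy-3-methoxy-4-methylphenyl)-6-methylhepta-1,5-dien-3-yl (2Z)-2-methylbut-2-enoate | C=C(c1cc(O)c(C)c(OC)c1O)[C@H](CC=C(C)C)OC(=O)/C(C)=C\C | target

## Summary

Total step count: 9.
Longest linear sequence: 8 steps (1 → 2 → 3 → 7 → 8 → 9 → 10 → 13 → 15; steps 1, 2, 4, 5, 6, 7, 8, 9).

## Steps most likely to fail, with fallbacks

**Step 4 (asymmetric lithiation and aldehyde addition).** The risks are carbamoyl migration in the β-alkoxide and a sluggish addition to the electron-rich, ortho-substituted aldehyde. The fallback sets out from 3 and 5 and comes back at 8. Aldehyde 3 is oxidised (NaClO2, NaH2PO4, 2-methylbut-2-ene, t-BuOH/H2O) to 2,3,5-trimethoxy-4-methylbenzoic acid F1. F1 is converted (oxalyl chloride, cat. DMF; then MeNH(OMe)·HCl, Et3N) into N,2,3,5-tetramethoxy-N,4-dimethylbenzamide F2. The same lithiated carbamate 6, made from 5 as before, is then acylated with F2 at −78 °C. The chelated tetrahedral adduct does not collapse until work-up, so no ketone is exposed to base, and ketone 8 is obtained directly; compound 7 and the oxidation of step 5 are bypassed.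

**Step 6 (methylenation of a hindered, epimerisable ketone).** The risk is low conversion at the congested carbonyl. The fallback sets out from 8 and comes back at 9, replacing the titanium methylene transfer by a two-stage Peterson olefination. The weakly basic organocerium reagent from Me3SiCH2Li and CeCl3 (THF, −78 °C) adds to 8 to give (3S)-2-hydroxy-6-methyl-2-(2,3,5-trimethoxy-4-methylphenyl)-1-(trimethylsilyl)hept-5-en-3-yl N,N-diisopropylcarbamate F3 as a mixture of C2 epimers. Elimination of the β-hydroxysilane (BF3·OEt2, CH2Cl2, −20 °C, or KH, THF, 0 °C) gives the terminal alkene 9 from either epimer.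

**Step 8 (angeloylation of a hindered secondary allylic alcohol).** The risks are slow acylation and isomerisation to the tiglate. The fallback sets out from 10 and comes back at 13, building the Z-alkene after the ester bond instead of carrying it in. Alcohol 10 is esterified (DCC, DMAP, CH2Cl2) with 2-[bis(2-methylphenoxy)phosphoryl]propanoic acid to give (3S)-6-methyl-2-(2,3,5-trimethoxy-4-methylphenyl)hepta-1,5-dien-3-yl 2-[bis(2-methylphenoxy)phosphoryl]propanoate F4. A Z-selective Horner–Wadsworth–Emmons reaction of the Ando type (NaH, THF, −78 °C; then acetaldehyde, −78 to 0 °C) then gives the (Z)-2-methylbut-2-enoate 13.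

## Further compounds

F1 | step 4 | 2,3,5-trimethoxy-4-methylbenzoic acid | OC(=O)c1cc(OC)c(C)c(OC)c1OC
F2 | step 4 | N,2,3,5-tetramethoxy-N,4-dimethylbenzamide | CON(C)C(=O)c1cc(OC)c(C)c(OC)c1OC
F3 | step 6 | (3S)-2-hydroxy-6-methyl-2-(2,3,5-trimethoxy-4-methylphenyl)-1-(trimethylsilyl)hept-5-en-3-yl N,N-diisopropylcarbamate (both C2 epimers) | C[Si](C)(C)CC(O)(c1cc(OC)c(C)c(OC)c1OC)[C@H](CC=C(C)C)OC(=O)N(C(C)C)C(C)C
F4 | step 8 | (3S)-6-methyl-2-(2,3,5-trimethoxy-4-methylphenyl)hepta-1,5-dien-3-yl 2-[bis(2-methylphenoxy)phosphoryl]propanoate | C=C(c1cc(OC)c(C)c(OC)c1OC)[C@H](CC=C(C)C)OC(=O)C(C)P(=O)(Oc1ccccc1C)Oc1ccccc1C
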